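**Plan**
1. Retrosynthesis: the two silyl ethers and the ring-B groups are removed first (O4'–prenyl bond, then the C5'–C(Me)2CH=CH2 bond by aromatic Claisen back to an O4'-prenyl ether, then that ether).
2. The core is traced to a cis-pterocarpan by adding a temporary C4–O2' bond. This bond and C2–C3 are cut together, giving an E-stilbene (C3=C4) that carries C2 on O1 as an acyloxymethyl ether. C3=C4 is cut by Wittig into two benzaldehyde-derived halves.
3. Forward: stilbene; one cascade closes the pyran ring (C2–C3) and then the temporary dihydrofuran ring (C4–O2'); ionic hydrogenation in the same flask reopens the latter; ring B is then finished and the silyl groups leave.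
4. Enabling feature: C2 sits on the aryl oxygen O1, ortho to the C4a–C4=C3 styrene unit of ring A, so an aryloxymethyl cation at C2 can reach C3. The 7-oxygen is para to C4a and stabilises the resulting C4 cation. The 2'-OH of ring B is ortho to C1' and can trap C4.
5. Stereochemistry: C3 (R) is the only stereocentre of the target. It is set in the cascade by a chiral confined Brønsted acid; the temporary C4 centre follows from cis ring fusion and is erased in the same step; no later step acts at C3.

Key step: step 6

Assumption: the sense of induction of the chiral acid cannot be predicted with certainty; the catalyst antipode that delivers (6aR,11aR)-11 and hence (3R)-12 is meant.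

**Route**

Step 1
Reactants: 1 2,4-dihydroxybenzaldehyde
Product: 2 2-hydroxy-4-[(triisopropylsilyl)oxy]benzaldehyde
Conditions: TIPSCl (1.05 equiv), imidazole, CH2Cl2, 0 °C
Reagents that add atoms: triisopropylsilyl chloride, CC(C)[Si](Cl)(C(C)C)C(C)C
Why: Silyl ether formation should go to O4, the more acidic and unchelated phenol, because the 2-OH is held in a hydrogen bond to the aldehyde.

Step 2
Reactants: 2 2-hydroxy-4-[(triisopropylsilyl)oxy]benzaldehyde
Product: 3 {2-formyl-5-[(triisopropylsilyl)oxy]phenoxy}methyl pivalate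
Conditions: NaH, THF, 0 °C; ClCH2OPiv, NaI (cat.), 0 °C to rt
Reagents that add atoms: chloromethyl pivalate, CC(C)(C)C(=O)OCCl
Why: Williamson-type O-alkylation of the sodium phenoxide with an α-chloro ether places the future C2 on O1 as an acyloxymethyl group that tolerates base but can be ionised by acid.

Step 3
Reactants: 4 4-(benzyloxy)-2-hydroxybenzaldehyde
Product: 5 5-(benzyloxy)-2-(hydroxymethyl)phenol
Conditions: NaBH4, MeOH–THF, 0 °C
Reagents that add atoms: none
Why: Borohydride reduction of an aryl aldehyde to the benzyl alcohol leaves the phenol and the benzyl ether untouched.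

Step 4
Reactants: 5 5-(benzyloxy)-2-(hydroxymethyl)phenol
Product: 6 [4-(benzyloxy)-2-hydroxybenzyl]triphenylphosphonium bromide
Conditions: PPh3·HBr, MeCN, 80 °C
Reagents that add atoms: triphenylphosphine hydrobromide, [Br-].c1ccc(cc1)[PH+](c1ccccc1)c1ccccc1
Why: Phosphonium salt formation from an o-hydroxybenzyl alcohol, which ionises under the acidic salt to the o-quinone methide or benzyl cation and is captured by triphenylphosphine.

Step 5
Reactants: 6 [4-(benzyloxy)-2-hydroxybenzyl]triphenylphosphonium bromide; 3 {2-formyl-5-[(triisopropylsilyl)oxy]phenoxy}methyl pivalate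
Product: 9 {2-[(E)-2-(4-(benzyloxy)-2-hydroxyphenyl)ethenyl]-5-[(triisopropylsilyl)oxy]phenoxy}methyl pivalate, via lithium phenoxide ylide 7 (not isolated), via stilbene E/Z mixture 8 (not isolated)
Conditions: LiHMDS (2.05 equiv), THF, −78 °C; 3, −78 to 0 °C; AcOH (1 equiv); then I2 (5 mol %), PhMe, 80 °C
Reagents that add atoms: none
Why: Wittig olefination of the semi-stabilised phenoxide benzylide with aldehyde 3, followed by iodine-catalysed Z to E equilibration, should give the thermodynamically favoured E-stilbene, and the hindered pivalate and the silyl ether should survive the amide base at low temperature.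

Step 6
Reactants: 9 {2-[(E)-2-(4-(benzyloxy)-2-hydroxyphenyl)ethenyl]-5-[(triisopropylsilyl)oxy]phenoxy}methyl pivalate
Product: 12 5-(benzyloxy)-2-{(3R)-7-[(triisopropylsilyl)oxy]chroman-3-yl}phenol, via C4 benzylic cation 10 (not isolated), via cis-pterocarpan 11 (not isolated)
Conditions: IDPi (BINOL-derived N-triflyl imidodiphosphorimidate Brønsted acid with 3,3'-aryl groups, 5 mol %, enantiomer giving (3R)-12), CHCl3 (0.02 M), −40 °C; then Et3SiH (10 equiv), TFA (10 equiv), same flask, −40 to 0 °C
Reagents that add atoms: none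
Why: Proposed new method: the chiral acid protonates the pivalate carbonyl of 9 and expels pivalic acid to give the aryloxymethyl oxocarbenium ion O1=C2H2(+) as a contact ion pair with the confined chiral anion; this cation adds through C2 to C3 of the E-stilbene (Prins-type, equally a cationic 6π closure of the 2-oxonia-triene C2=O1–C8a=C4a–C4=C3) to give cation 10 at C4, which the ring-B 2'-OH traps as cis-pterocarpan 11. Triethylsilane and trifluoroacetic acid, added to the same flask once 9 is consumed, then reopen the temporary C4–O2' bond of 11 to the same para-silyloxy-stabilised cation and deliver hydride to C4 (ionic hydrogenation of a benzylic aryl ether), which removes the temporary ring and frees the 2'-OH of 12 without touching C3 or the benzyl and silyl ethers. The closest known reaction types are chiral-acid (counter-anion-directed) Prins cyclisations and oxa-Pictet–Spengler reactions of oxocarbenium ions, Lewis-acid Prins cyclisations of α-acyloxy ethers, acid-catalysed Prins reactions of styrenes with formaldehyde, and the stepwise addition of aryloxycarbenium ions to styrenes; new here are the acyloxymethyl aryl ether as cation source and the phenol-terminated stilbene cascade under asymmetric control. The pyran ring closes 6-endo-trig at both the oxocarbenium ion and the alkene, and the temporary dihydrofuran ring closes 5-exo-trig at the quinone-methide-like C4=C4a unit of 10. C3 (C6a of 11) is set in the C2–C3 bond formation by the chiral anion, which is hydrogen-bonded to the 2'-OH and selects one helical conformer of the oxonia-triene; C4 (C11a) follows from the substrate because only the cis-fused 6/5 system is free of strain, and it is erased by the hydride transfer. The step needs C2–C3 over C2–C4 bonding, secured by the disfavoured 5-endo-trig geometry of the latter, by the E-alkene that places the ring-B aryl outside the closing termini and by the para 7-silyloxy group of ring A that stabilises charge at C4; it needs clean ionisation to the aryloxymethyl cation, secured by the acyl group that makes pivalate and not the phenol the leaving group; it needs capture of 10 faster than loss of H3, secured first by the 2'-OH held next to C4 and then by the excess of silane at low temperature.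

Step 7
Reactants: 12 5-(benzyloxy)-2-{(3R)-7-[(triisopropylsilyl)oxy]chroman-3-yl}phenol
Product: 13 (3R)-3-{4-(benzyloxy)-2-[(triisopropylsilyl)oxy]phenyl}-7-[(triisopropylsilyl)oxy]chroman
Conditions: TIPSOTf (1.3 equiv), 2,6-lutidine, CH2Cl2, 0 °C to rt
Reagents that add atoms: triisopropylsilyl trifluoromethanesulfonate, CC(C)[Si](OS(=O)(=O)C(F)(F)F)(C(C)C)C(C)C
Why: Silyl ether formation with the silyl triflate is reactive enough for the hindered ortho-substituted phenol and masks O2' so that only O4' can be alkylated later.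

Step 8
Reactants: 13 (3R)-3-{4-(benzyloxy)-2-[(triisopropylsilyl)oxy]phenyl}-7-[(triisopropylsilyl)oxy]chroman
Product: 14 4-{(3R)-7-[(triisopropylsilyl)oxy]chroman-3-yl}-3-[(triisopropylsilyl)oxy]phenol
Conditions: H2 (1 atm), Pd/C, EtOAc, rt
Reagents that add atoms: none
Why: Hydrogenolysis of the benzyl ether over palladium on carbon frees the 4'-OH alone, since no alkene is present yet and the aryl silyl ethers and the chroman are inert.

Step 9
Reactants: 14 4-{(3R)-7-[(triisopropylsilyl)oxy]chroman-3-yl}-3-[(triisopropylsilyl)oxy]phenol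
Product: 15 (3R)-3-{4-[(3-methylbut-2-en-1-yl)oxy]-2-[(triisopropylsilyl)oxy]phenyl}-7-[(triisopropylsilyl)oxy]chroman
Conditions: prenyl bromide, K2CO3, acetone, rt
Reagents that add atoms: prenyl bromide (1-bromo-3-methylbut-2-ene), CC(C)=CCBr
Why: Williamson ether synthesis on the single free phenol gives the aryl prenyl ether.

Step 10
Reactants: 15 (3R)-3-{4-[(3-methylbut-2-en-1-yl)oxy]-2-[(triisopropylsilyl)oxy]phenyl}-7-[(triisopropylsilyl)oxy]chroman
Product: 17 2-(2-methylbut-3-en-2-yl)-4-{(3R)-7-[(triisopropylsilyl)oxy]chroman-3-yl}-5-[(triisopropylsilyl)oxy]phenol, via ortho-dienone 16 (not isolated)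
Conditions: Eu(fod)3 (10 mol %; fod = 6,6,7,7,8,8,8-heptafluoro-2,2-dimethyloctane-3,5-dionate), CHCl3, 60 °C
Reagents that add atoms: none
Why: Aromatic Claisen rearrangement ([3,3]) of the aryl prenyl ether under mild europium Lewis acid catalysis should carry the tertiary allyl terminus to C5' (ortho to O4', para to O2') and not to C3', which lies between two oxygen substituents under the bulky 2'-silyloxy group; dienone 16 then tautomerises to the phenol and no stereocentre is formed.

Step 11
Reactants: 17 2-(2-methylbut-3-en-2-yl)-4-{(3R)-7-[(triisopropylsilyl)oxy]chroman-3-yl}-5-[(triisopropylsilyl)oxy]phenol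
Product: 18 (3R)-3-{4-[(3-methylbut-2-en-1-yl)oxy]-5-(2-methylbut-3-en-2-yl)-2-[(triisopropylsilyl)oxy]phenyl}-7-[(triisopropylsilyl)oxy]chroman
Conditions: prenyl bromide, K2CO3, Bu4NI (cat.), acetone, 50 °C
Reagents that add atoms: prenyl bromide (1-bromo-3-methylbut-2-ene), CC(C)=CCBr
Why: Williamson ether synthesis on the hindered phenol should still proceed, because the ortho tert-alkyl group slows but does not block O-alkylation and the silyl ethers tolerate carbonate in acetone.

Step 12
Reactants: 18 (3R)-3-{4-[(3-methylbut-2-en-1-yl)oxy]-5-(2-methylbut-3-en-2-yl)-2-[(triisopropylsilyl)oxy]phenyl}-7-[(triisopropylsilyl)oxy]chroman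
Product: 19 Manuifolin D, (3R)-3-[2-hydroxy-4-(3-methylbut-2-enyloxy)-5-(2-methylbut-3-en-2-yl)phenyl]chroman-7-ol
Conditions: TBAF (2.5 equiv), AcOH (2.5 equiv), THF, 0 °C
Reagents that add atoms: none
Why: Fluoride cleavage of both aryl silyl ethers under acetic acid buffering should spare the aryl prenyl ether, the terminal alkene and C3.

**Compound list**
1 | 2,4-dihydroxybenzaldehyde | O=Cc1ccc(O)cc1O | starting material
2 | 2-hydroxy-4-[(triisopropylsilyl)oxy]benzaldehyde | O=Cc1ccc(O[Si](C(C)C)(C(C)C)C(C)C)cc1O | intermediate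
3 | {2-formyl-5-[(triisopropylsilyl)oxy]phenoxy}methyl pivalate | O=Cc1ccc(O[Si](C(C)C)(C(C)C)C(C)C)cc1OCOC(=O)C(C)(C)C | intermediate
4 | 4-(benzyloxy)-2-hydroxybenzaldehyde | O=Cc1ccc(OCc2ccccc2)cc1O | starting material
5 | 5-(benzyloxy)-2-(hydroxymethyl)phenol | OCc1ccc(OCc2ccccc2)cc1O | intermediate
6 | [4-(benzyloxy)-2-hydroxybenzyl]triphenylphosphonium bromide | [Br-].Oc1cc(OCc2ccccc2)ccc1C[P+](c1ccccc1)(c1ccccc1)c1ccccc1 | intermediate
7 | lithium 5-(benzyloxy)-2-[(triphenylphosphoranylidene)methyl]phenoxide (ylide, not isolated) | [Li+].[O-]c1cc(OCc2ccccc2)ccc1C=P(c1ccccc1)(c1ccccc1)c1ccccc1 | intermediate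
8 | E/Z mixture of {2-[2-(4-(benzyloxy)-2-hydroxyphenyl)ethenyl]-5-[(triisopropylsilyl)oxy]phenoxy}methyl pivalate (not isolated) | CC(C)(C)C(=O)OCOc1cc(O[Si](C(C)C)(C(C)C)C(C)C)ccc1C=Cc1ccc(OCc2ccccc2)cc1O | intermediate
9 | {2-[(E)-2-(4-(benzyloxy)-2-hydroxyphenyl)ethenyl]-5-[(triisopropylsilyl)oxy]phenoxy}methyl pivalate | CC(C)(C)C(=O)OCOc1cc(O[Si](C(C)C)(C(C)C)C(C)C)ccc1/C=C/c1ccc(OCc2ccccc2)cc1O | intermediate
10 | (3R)-3-[4-(benzyloxy)-2-hydroxyphenyl]-7-[(triisopropylsilyl)oxy]chroman-4-ylium (C4 benzylic cation, not isolated) | Oc1cc(OCc2ccccc2)ccc1[C@@H]1COc2cc(O[Si](C(C)C)(C(C)C)C(C)C)ccc2[CH+]1 | intermediate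
11 | (6aR,11aR)-9-(benzyloxy)-3-[(triisopropylsilyl)oxy]-6a,11a-dihydro-6H-[1]benzofuro[3,2-c]chromene (cis-pterocarpan, not isolated) | C1Oc2cc(O[Si](C(C)C)(C(C)C)C(C)C)ccc2[C@@H]2Oc3cc(OCc4ccccc4)ccc3[C@H]12 | intermediate
12 | 5-(benzyloxy)-2-{(3R)-7-[(triisopropylsilyl)oxy]chroman-3-yl}phenol | Oc1cc(OCc2ccccc2)ccc1[C@@H]1COc2cc(O[Si](C(C)C)(C(C)C)C(C)C)ccc2C1 | intermediate
13 | (3R)-3-{4-(benzyloxy)-2-[(triisopropylsilyl)oxy]phenyl}-7-[(triisopropylsilyl)oxy]chroman | CC(C)[Si](Oc1cc(OCc2ccccc2)ccc1[C@@H]1COc2cc(O[Si](C(C)C)(C(C)C)C(C)C)ccc2C1)(C(C)C)C(C)C | intermediate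
14 | 4-{(3R)-7-[(triisopropylsilyl)oxy]chroman-3-yl}-3-[(triisopropylsilyl)oxy]phenol | Oc1ccc([C@@H]2COc3cc(O[Si](C(C)C)(C(C)C)C(C)C)ccc3C2)c(O[Si](C(C)C)(C(C)C)C(C)C)c1 | intermediate
15 | (3R)-3-{4-[(3-methylbut-2-en-1-yl)oxy]-2-[(triisopropylsilyl)oxy]phenyl}-7-[(triisopropylsilyl)oxy]chroman | CC(C)=CCOc1ccc([C@@H]2COc3cc(O[Si](C(C)C)(C(C)C)C(C)C)ccc3C2)c(O[Si](C(C)C)(C(C)C)C(C)C)c1 | intermediate
16 | 6-(2-methylbut-3-en-2-yl)-4-{(3R)-7-[(triisopropylsilyl)oxy]chroman-3-yl}-3-[(triisopropylsilyl)oxy]cyclohexa-2,4-dien-1-one (ortho-dienone, C6 unassigned, not isolated) | C=CC(C)(C)C1C=C([C@@H]2COc3cc(O[Si](C(C)C)(C(C)C)C(C)C)ccc3C2)C(O[Si](C(C)C)(C(C)C)C(C)C)=CC1=O | intermediate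
17 | 2-(2-methylbut-3-en-2-yl)-4-{(3R)-7-[(triisopropylsilyl)oxy]chroman-3-yl}-5-[(triisopropylsilyl)oxy]phenol | C=CC(C)(C)c1cc([C@@H]2COc3cc(O[Si](C(C)C)(C(C)C)C(C)C)ccc3C2)c(O[Si](C(C)C)(C(C)C)C(C)C)cc1O | intermediate
18 | (3R)-3-{4-[(3-methylbut-2-en-1-yl)oxy]-5-(2-methylbut-3-en-2-yl)-2-[(triisopropylsilyl)oxy]phenyl}-7-[(triisopropylsilyl)oxy]chroman | C=CC(C)(C)c1cc([C@@H]2COc3cc(O[Si](C(C)C)(C(C)C)C(C)C)ccc3C2)c(O[Si](C(C)C)(C(C)C)C(C)C)cc1OCC=C(C)C | intermediate
19 | Manuifolin D, (3R)-3-[2-hydroxy-4-(3-methylbut-2-enyloxy)-5-(2-methylbut-3-en-2-yl)phenyl]chroman-7-ol | C=CC(C)(C)c1cc([C@@H]2COc3cc(O)ccc3C2)c(O)cc1OCC=C(C)C | target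

**Totals**
Total step count: 12. Longest linear sequence: 10 steps (steps 1, 2 and 5 to 12, or equally steps 3, 4 and 5 to 12).

**Steps most likely to fail**

Step 6. The chiral acid may ionise the acyloxymethyl ether too slowly, or the chiral anion may discriminate the two faces of C3 poorly. During the reductive opening the reopened C4 cation may lose the C3 proton before hydride transfer, which would erode the configuration at C3, or it may alkylate an electron-rich ring of a second molecule. The fallback separates ring construction from stereocontrol and sets out from 9. An achiral Lewis acid (BF3·OEt2, CH2Cl2, −78 °C) should promote the cyclisation as a Prins cyclisation of an α-acyloxy ether, a known reaction type, with no demand for asymmetric induction, to give racemic cis-9-(benzyloxy)-3-[(triisopropylsilyl)oxy]-6a,11a-dihydro-6H-[1]benzofuro[3,2-c]chromene F1. Warming with p-TsOH in toluene should open it by loss of H6a, the known behaviour of pterocarpans in acid, to 5-(benzyloxy)-2-{7-[(triisopropylsilyl)oxy]-2H-chromen-3-yl}phenol F2. Asymmetric hydrogenation of this 3-aryl-2H-chromene with [Ir(cod)(L*)]BArF (monovalent iridium; cod = 1,5-cyclooctadiene, L* = a chiral phosphino-oxazoline, BArF = tetrakis[3,5-bis(trifluoromethyl)phenyl]borate) under H2 (50 bar) in CH2Cl2 would then set C3 and return to the route at 12.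

Step 10. The allyl group may migrate in part to C3', the 1,1-dimethylallyl group may isomerise further (abnormal Claisen), the o-allylphenol may cyclise onto its alkene, or the prenyl group may be lost. The fallback forms the aryl–C bond by cross-coupling and sets out from 14. Bromination with NBS (MeCN, −20 °C) should go ortho to the free OH at C5', since C3' is shielded by two oxygen substituents, to give 2-bromo-4-{(3R)-7-[(triisopropylsilyl)oxy]chroman-3-yl}-5-[(triisopropylsilyl)oxy]phenol F3. Suzuki–Miyaura coupling with prenylboronic acid pinacol ester, under ligand control for the branched (γ) product (Pd(OAc)2 with a bulky dialkylbiarylphosphine, K3PO4, THF–H2O, 40 °C), would attach the 1,1-dimethylallyl group and return to the route at 17.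

Step 5. The amide base or the phenoxide ylide may attack the acyloxymethyl ester, the olefination of the lithium phenoxide ylide may be sluggish, and the Z to E equilibration may stall or iodine may promote cyclisation of the 2-hydroxystilbene. The fallback forms the stilbene by Mizoroki–Heck arylation, which gives the E-alkene directly and needs no phenoxide ylide, and sets out from 3. Wittig methylenation (Ph3P=CH2 from methyltriphenylphosphonium bromide and KHMDS, THF, −78 to 0 °C) should give {2-ethenyl-5-[(triisopropylsilyl)oxy]phenoxy}methyl pivalate F4. Heck coupling of this styrene with 5-(benzyloxy)-2-iodophenol (Pd(OAc)2, P(o-tol)3, Et3N, DMF, 90 °C) should arylate the terminal alkene carbon and return to the route at 9.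

**Further compounds**
F1 | step 6 | racemic cis-9-(benzyloxy)-3-[(triisopropylsilyl)oxy]-6a,11a-dihydro-6H-[1]benzofuro[3,2-c]chromene (both enantiomers, descriptors omitted) | C1Oc2cc(O[Si](C(C)C)(C(C)C)C(C)C)ccc2C2Oc3cc(OCc4ccccc4)ccc3C12
F2 | step 6 | 5-(benzyloxy)-2-{7-[(triisopropylsilyl)oxy]-2H-chromen-3-yl}phenol | Oc1cc(OCc2ccccc2)ccc1C1=Cc2ccc(O[Si](C(C)C)(C(C)C)C(C)C)cc2OC1
F3 | step 10 | 2-bromo-4-{(3R)-7-[(triisopropylsilyl)oxy]chroman-3-yl}-5-[(triisopropylsilyl)oxy]phenol | Oc1cc(O[Si](C(C)C)(C(C)C)C(C)C)c([C@@H]2COc3cc(O[Si](C(C)C)(C(C)C)C(C)C)ccc3C2)cc1Br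
F4 | step 5 | {2-ethenyl-5-[(triisopropylsilyl)oxy]phenoxy}methyl pivalate | C=Cc1ccc(O[Si](C(C)C)(C(C)C)C(C)C)cc1OCOC(=O)C(C)(C)C
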